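**Remark on the chemistry:** the target, 5,7-dihydroxy-2-heptacosyl-4H-chromen-4-one, has no stereocentre and no stereogenic double bond, so "single enantiomer" is taken to mean the achiral compound itself; no stereocontrol is needed.

**Retrosynthetic overview**
1. The γ-pyranone ring (O1–C2–C3–C4–C4a–C8a) is cut at three bonds at once, C4–C4a, C3–C4 and O1–C2. This gives 2-iodophloroglucinol, carbon monoxide (C4 and its oxygen) and nonacos-1-yne (C2, C3 and the C27 chain).
2. The feature used is the 5,7-dihydroxylated A ring (C4a–C8a), which is a phloroglucinol ring. Its threefold symmetry allows only one mono-iodide and makes both ortho hydroxyls equivalent for ring closure, so no protecting group is needed.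
3. Nonacos-1-yne comes from octacosanal by one-carbon homologation, and octacosanal from commercial octacosan-1-ol (C28).
4. Ring order: the benzene ring is bought; the pyranone ring is the only ring formed, in the last step.

Key step: step 4

**Route**

Step 1
Reactants: 1 phloroglucinol (benzene-1,3,5-triol)
Product: 2 2-iodobenzene-1,3,5-triol (2-iodophloroglucinol)
Conditions: I2 (1.0 equiv), NaHCO3 (1.1 equiv), THF/H2O 1:1, 0 °C, dark; used promptly
Reagents that add atoms: iodine, II
Why: Electrophilic aromatic iodination of a very electron-rich arene whose three C–H positions are equivalent by symmetry, so only one mono-iodide can form, and one equivalent of iodine at 0 °C with bicarbonate should limit over-iodination.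

Step 2
Reactants: 3 octacosan-1-ol
Product: 4 octacosanal
Conditions: TEMPO (10 mol %), PhI(OAc)2 (1.1 equiv), CH2Cl2, 35 °C
Reagents that add atoms: none
Why: TEMPO/oxoammonium-catalysed oxidation of a primary alcohol with a hypervalent iodine co-oxidant should stop at the aldehyde in anhydrous medium, and warm dichloromethane keeps the waxy alcohol in solution.

Step 3
Reactants: 4 octacosanal
Product: 6 nonacos-1-yne, via 1-diazononacos-1-ene 5 (not isolated)
Conditions: Ohira–Bestmann reagent (1.3 equiv), K2CO3 (2 equiv), THF/MeOH 2:1, 35 °C
Reagents that add atoms: dimethyl (1-diazo-2-oxopropyl)phosphonate (Ohira–Bestmann reagent), COP(=O)(OC)C(=[N+]=[N-])C(C)=O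
Why: Seyferth–Gilbert homologation in the Ohira–Bestmann variant, in which methanolysis frees the diazomethylphosphonate anion, Horner–Wadsworth–Emmons-type olefination gives diazoalkene 5, and loss of N2 with 1,2-hydrogen shift of the alkylidene carbene gives the terminal alkyne under a carbonate base mild enough for an enolisable aldehyde.

Step 4
Reactants: 2 2-iodobenzene-1,3,5-triol (1.5 equiv); 6 nonacos-1-yne (1.0 equiv)
Product: 9 5,7-dihydroxy-2-heptacosyl-4H-chromen-4-one, via 1-(2,4,6-trihydroxyphenyl)triacont-2-yn-1-one 7 (not isolated), via (E)-3-(diethylamino)-1-(2,4,6-trihydroxyphenyl)triacont-2-en-1-one 8 (not isolated)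
Conditions: PdCl2(dppf) (5 mol %), CO (10 bar), Et2NH/DMF 1:3, 80 °C, copper-free, degassed; then 1 M HCl work-up
Reagents that add atoms: carbon monoxide, [C-]#[O+]
Why: Pd(0) inserts into the C–I bond of 2, CO insertion gives an aroyl–Pd(II) species, amine-assisted alkynylation with 6 and reductive elimination form the C4–C4a and C3–C4 bonds of ynone 7, diethylamine adds to 7 to give the push–pull enaminone 8, and the ortho hydroxyl displaces diethylamine at C3 of 8 by addition–elimination to form the O1–C2 bond. The closest known reaction type is the Pd-catalysed carbonylative Sonogashira annulation of o-iodophenols with terminal alkynes, alkyl alkynes included, in secondary amines, which gives chromones and flavones. The pyranone ring closes 6-endo-trig on the enaminone C=C (formally 6-endo-dig on the ynone), and the amine pathway steers away from 5-exo-dig closure to an aurone-type benzofuranone. No stereocentre is formed, and the geometry of 8 is irrelevant because its push–pull double bond rotates and is consumed. The step needs carbonylative rather than direct coupling (which would lead to a 2-alkylbenzofuran) and alkynylation rather than amino- or phenoxy-carbonylation of the aroyl–Pd; CO pressure, the absence of copper and the fast CO insertion of an electron-rich aryl–Pd should secure the first, and the excess of cheap 2 covers losses to the second. Regiochemistry needs no control because 2 is symmetric about its C–I axis, so either ortho hydroxyl gives the same chromone and the two spectator hydroxyls end as 5-OH and 7-OH.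

**Compound list**
1 | phloroglucinol (benzene-1,3,5-triol) | Oc1cc(O)cc(O)c1 | starting material
2 | 2-iodobenzene-1,3,5-triol | Oc1cc(O)c(I)c(O)c1 | intermediate
3 | octacosan-1-ol | CCCCCCCCCCCCCCCCCCCCCCCCCCCCO | starting material
4 | octacosanal | CCCCCCCCCCCCCCCCCCCCCCCCCCCC=O | intermediate
5 | 1-diazononacos-1-ene | CCCCCCCCCCCCCCCCCCCCCCCCCCCC=C=[N+]=[N-] | intermediate (not isolated)
6 | nonacos-1-yne | CCCCCCCCCCCCCCCCCCCCCCCCCCCC#C | intermediate
7 | 1-(2,4,6-trihydroxyphenyl)triacont-2-yn-1-one | CCCCCCCCCCCCCCCCCCCCCCCCCCCC#CC(=O)c1c(O)cc(O)cc1O | intermediate (not isolated)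
8 | (E)-3-(diethylamino)-1-(2,4,6-trihydroxyphenyl)triacont-2-en-1-one | CCCCCCCCCCCCCCCCCCCCCCCCCCC/C(N(CC)CC)=C\C(=O)c1c(O)cc(O)cc1O | intermediate (not isolated)
9 | 5,7-dihydroxy-2-heptacosyl-4H-chromen-4-one | CCCCCCCCCCCCCCCCCCCCCCCCCCCc1cc(=O)c2c(O)cc(O)cc2o1 | target

**Step count**
Total steps: 4. Longest linear sequence: 3 (steps 2, 3, 4).

**Steps most likely to fail**

Step 4. The aroyl–palladium intermediate may be intercepted by a phenoxide oxygen of a second polyphenol molecule or by diethylamine faster than by the alkyne. The electron-rich iodotriol may also lose iodine under the basic conditions before oxidative addition, leaving the alkyne unconverted. The fallback sets out from 6 and comes back at 9. It replaces the three-component carbonylation by a two-component acylation with masked phenols and a separate ring closure. Acyl Sonogashira coupling of 6 with commercial 2,4,6-trimethoxybenzoyl chloride (PdCl2(PPh3)2, CuI, Et3N, THF, rt) should give 1-(2,4,6-trimethoxyphenyl)triacont-2-yn-1-one F1. Heating F1 in 48% HBr/AcOH at reflux should close the pyranone ring through the ortho methoxy oxygen with loss of bromomethane and cleave the two remaining methyl ethers, giving 9. The β-bromoenone and 1,3-diketone side paths converge on the same chromone.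

Step 1. Over-iodination to di- and tri-iodides, and oxidative darkening with loss of iodine during isolation of the unprotected iodotriol, may prevent clean supply of 2. The fallback sets out from 1 and comes back at 2. It fixes the number and site of iodine by directed metalation instead of electrophilic substitution on the free triol. Protection of 1 (MOMCl, i-Pr2NEt, CH2Cl2, 0 °C to rt) should give 1,3,5-tris(methoxymethoxy)benzene F2. Ortho-lithiation between two MOM ethers (n-BuLi, THF, 0 °C) and iodine quench at −78 °C should give the storable 2-iodo-1,3,5-tris(methoxymethoxy)benzene F3. Acetal cleavage (HCl, MeOH, rt) immediately before step 4 releases 2.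

Step 3. The waxy aldehyde may precipitate from the methanolic medium, and carbonate-induced self-aldol condensation may outrun a slow olefination. The fallback sets out from 4 and comes back at 6. It is a Corey–Fuchs sequence run entirely in aprotic solvents. Dibromo-olefination (CBr4, PPh3, CH2Cl2, 0 °C to rt) should give 1,1-dibromononacos-1-ene F4. Treatment with n-BuLi (2.2 equiv, THF, −78 to 0 °C; Fritsch–Buttenberg–Wiechell rearrangement) and aqueous NH4Cl quench should give 6.

**Further compounds**
F1 | step 4 | 1-(2,4,6-trimethoxyphenyl)triacont-2-yn-1-one | CCCCCCCCCCCCCCCCCCCCCCCCCCCC#CC(=O)c1c(OC)cc(OC)cc1OC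
F2 | step 1 | 1,3,5-tris(methoxymethoxy)benzene | COCOc1cc(OCOC)cc(OCOC)c1
F3 | step 1 | 2-iodo-1,3,5-tris(methoxymethoxy)benzene | COCOc1cc(OCOC)c(I)c(OCOC)c1
F4 | step 3 | 1,1-dibromononacos-1-ene | CCCCCCCCCCCCCCCCCCCCCCCCCCCC=C(Br)Br
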